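The readings stem from a simulated flask for substances that don't exist; the scatter is artificial.

0.364 is what Thursday's flask kept at 50.0 min, counted as target standing per substrate consumed. We carry this selectivity as φ. The zero of our scale is φ = 1, the case where each consumed substrate stands as target.

| flask | substrate | gas phase | remark | time |
|---|---|---|---|---|
| Sunday's | 0.57 M | 90 mM (held) | the very flask that is asked about, followed so far |  |
| Thursday's | 0.85 M | 90 mM (held) | run made earlier |  |
| flask | 0.57 M | 90 mM (held) |  | 50 min |

| run | time / min | target / % | substrate / % |
|---|---|---|---|
| Sunday's | 0.500 | 0.1 | 99.1 |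
| Sunday's | 0.833 | 0.8 | 99.5 |
| Sunday's | 1.33 | 1.7 | 98.1 |
| Sunday's | 2.00 | 2.2 | 97.2 |
| Sunday's | 4.00 | 6.9 | 92.3 |
| Sunday's | 6.00 | 11.4 | 86.4 |
| Thursday's | 4.00 | 5.5 | 93.1 |
| Thursday's | 6.00 | 9.1 | 88.6 |
| Thursday's | 12.0 | 16.3 | 74.7 |
| Thursday's | 20.0 | 23.7 | 55.5 |
| Thursday's | 30.0 | 28.9 | 34.5 |
| Thursday's | 50.0 | 33.2 | 8.7 |

(standard deviation of a reading: 0.3 percentage points)

1. the target standing at 50 min, as a percentage of the substrate charged
2. the change that raises the amount of target at 50 min, in percent of the substrate charged most ("none" if none brings more than 2 percentage points) (eta / theta / none)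
3. amount of target at 50 min, in percent of the substrate charged, after theta

- eta: doubling the transfer coefficient of the gas phase, all else as stated
- theta: doubling the saturation concentration of gas phase, all else as stated

- at the start none of the gas phase is in solution

Does the gap below 1 follow the charge? At 6.00 min, Sunday's flask reads φ = 0.838 and Thursday's 0.798. The ratio of their gaps is 0.802, a loose reading given the scatter, against a charge ratio of 0.671.

What does that give at 50 min? Scaling Thursday's final gap by this ratio, our reckoning gives φ = 0.490. Sunday's flask had used more substrate at 6.00 min (86.4% left against 88.6%), but we take Thursday's final 8.7% as its rest, so target stands near 44.7%.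

What can gas add? Turning that rest into target at this φ brings 4.3 percentage points, which is more than 2 points. Sunday's target rate between 4.00 min and 6.00 min is 2.05 times that of the first 2.00 min, so the rate reads as still climbing where these readings end, and they do not show how long the climb lasts. We choose theta as a judgement that these readings do not prove, with about 49.0%.

The forecast gave 44%, theta and 60%, saying “Doubling csat doubles dissolved gas at every stage”. The flask gives 40.5%, and theta is best, adding 3.5 points against 1.3 points for eta, for 44.0%.

    gas phase ⇌ dissolved gas, rate k1*(csat - [dissolved gas]) (kL = 0.00426 /s)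
    substrate + dissolved gas → target (k = 0.0164 /M/s)
    substrate + target → side product (k = 9.05 × 10⁻⁴ /M/s)
    target → over-reaction product (k = 2.60 × 10⁻⁴ /s)

The flask's φ is 0.429, less than our 0.490. At 50.0 min, target is made at 0.615 of the rate at which it is used up, and over-reaction takes 8.9 times what the side-product step takes. Drawing a line through Thursday's φ and this flask's gives 0.484 for the neighbour charged with 0.34 M. That neighbour computes to 47.3% target with 3.6% substrate left, a φ of 0.491.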